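A reading taken at 2.50 h in the alpha run poses the question for this flask: of the substrate lost so far, what chance has a molecule of being target already?

| flask | substrate | partner | remark | time |
|---|---|---|---|---|
| alpha | 27 mM | 1.1 equiv | run made earlier |  |
| beta | 38 mM | 1.1 equiv | run made earlier |  |
| theta | 59 mM | 1.1 equiv | run made earlier |  |
| gamma | 27 mM | 2.2 equiv | run made earlier |  |
| dawn | 27 mM | 1.10 equiv | everything together at the start | 30 h |
| spring | 27 mM | 1.10 equiv (fed, over 25 h) | all else is in the flask from the start; the feed brings no volume worth counting | 30 h |
| dusk | 27 mM (fed, over 25 h) | 1.10 equiv | all else is in the flask from the start; the feed brings no volume worth counting | 30 h |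

| run | time / h | target / % | substrate / % |
|---|---|---|---|
| alpha | 2.50 | 5 | 69 |
| alpha | 5.00 | 12 | 53 |
| alpha | 8.00 | 15 | 39 |
| alpha | 15.0 | 19 | 27 |
| alpha | 30.0 | 25 | 26 |
| beta | 8.00 | 17 | 37 |
| beta | 15.0 | 22 | 25 |
| beta | 20.0 | 23 | 24 |
| beta | 30.0 | 21 | 22 |
| beta | 40.0 | 21 | 21 |
| theta | 3.00 | 9 | 63 |
| theta | 10.0 | 22 | 31 |
| theta | 15.0 | 21 | 25 |
| theta | 25.0 | 24 | 19 |
| theta | 40.0 | 22 | 19 |
| gamma | 3.00 | 9 | 62 |
| gamma | 10.0 | 23 | 30 |
| gamma | 15.0 | 24 | 21 |
| gamma | 25.0 | 27 | 16 |
| gamma | 40.0 | 26 | 16 |

(standard deviation of a reading: 1.5 percentage points)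



1. the flask with the highest amount of target, in percent of the substrate charged ("all alike" if they lie within 1.5 percentage points) (dawn / spring / dusk / all alike)
2. final target, as a percentage of the substrate charged, in dawn
3. final target, as a percentage of the substrate charged, in spring
4. final target, as a percentage of the substrate charged, in dusk

In those first hours of alpha, substrate falls with a time constant of about 6.74 h, read from that one point, and 31.0 % of the charge has gone while target reads 5 %. The chance is then 0.161. By 8.00 h in alpha it reads 0.246, more than at first, so target trails the loss of substrate. At 30.0 h, substrate in alpha stands at 26 % and target at 25 %, and the remaining 49.0 % of the charge is neither, so it stands in forms these readings do not show.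

The end value of the chance, target per substrate lost (the selectivity), is averaged over the last readings of alpha, beta and theta, all at 1.1 equiv of partner: 0.292. My own reckoning for dawn multiplies it by the 74.0 % lost in alpha, which gives 21.6 %. No earlier run was fed, so this reckoning is untried on spring and dusk.

The forecast, which says “Target is stable and takes about 0.29 of substrate consumed”, gives 23 % for dawn, 21.5 % for spring and 11 % for dusk, and names dawn as the best flask.

The flasks give 22.0 % in dawn, 18.5 % in spring and 25.8 % in dusk, so dusk holds the most target. Dusk ends with 4.80 % of over-reaction product, less than the 13.0 % in dawn. The carried chance on the 70.2 % of substrate lost in dusk gives 20.5 %, but dusk's own chance is 0.367, higher than the carried value.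

    open intermediate + second intermediate ⇌ target (K = 33.0 M⁻¹, k = 29.5 M⁻¹ h⁻¹)
    substrate ⇌ open intermediate (K = 1.60, k = 0.174 h⁻¹)
    partner → second intermediate (k = 0.160 h⁻¹)
    partner + target → over-reaction product (k = 9.64 M⁻¹ h⁻¹)

The neighbour of spring fed 2.80 equiv of partner keeps 14.1 % of its substrate at 30.0 h, so the chance, read at 1.1 equiv of partner, gives 25.1 % of target. The computed flask holds 19.2 %, a chance of 0.224.

(The readings stem from a simulated flask with constants of no real substance; noise was put on by code.)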